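The numbers in the tables were computed with constants of no real substance.

In a one-step world L + Q → J runs until the smaller charge ends, so the blue flask should climb to 0.200 M of J. Read the table instead.

| flask | L | Q | time |
|---|---|---|---|
| blue | 0.200 M | 0.220 M |  |
| violet | 0.0800 M | 0.100 M |  |
| green | 0.400 M | 0.220 M |  |
| amber | 0.600 M | 0.660 M | 9.5 h |

| blue run: time / h | blue run: [J] / M | violet run: time / h | violet run: [J] / M | green run: time / h | green run: [J] / M |
|---|---|---|---|---|---|
| 0.72 | 0.0259 | 0.72 | 0.0020 | 0.72 | 0.0633 |
| 2.2 | 0.0597 | 2.2 | 0.0053 | 2.2 | 0.1368 |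
| 4.2 | 0.0855 | 4.2 | 0.0166 | 4.2 | 0.1476 |
| 6.6 | 0.1018 | 6.6 | 0.0204 | 6.6 | 0.1502 |
| 9.5 | 0.1043 | 9.5 | 0.0236 | 9.5 | 0.1532 |

(each reading ± 0.002 M)

- Overall: L + Q -> J.
- Constant volume, constant temperature.
- An order is taken over about fifteen percent of the charge, up and down.

1. how the opening rate goes with [Q] round the charge of the blue run: the exponent of the rate at two percent of L gone to J
2. how the opening rate goes with [L] round the charge of the blue run: the exponent of the rate at two percent of L gone to J (one fixed amount of J, the same in the runs compared)
3. J in the amber run at 9.5 h, as a share of the L charged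

Blue levels at 0.1043 M, below that limit, with 0.0957 M of L unconverted. Green levels at 0.1532 M, with 0.247 M of L unconverted. Both flasks level with L still in them, so take two ways to the amber number.

First way: suppose a reversal. Form J over the product of unconverted L and unconverted Q; blue reads 9.42 M⁻¹ and green 9.29 M⁻¹. Their mean, with amber taken to its plateau by 9.5 h, puts amber at 0.417 M, or 69.5% of its L.

Second way: suppose Q is lost by a path that needs no L, while making J needs L, that both paths go with Q alike, and that a plateau marks the end of Q. Then the share of Q reaching J, its selectivity, is mean L over mean L plus the even level, the L at which Q splits equally between J and loss. Mean L lies halfway between the charge and the L left at the plateau. Blue reads 0.164 M and green 0.141 M, so take the mean, 0.153 M. Amber, again taken to its plateau by 9.5 h, then reaches 0.466 M, or 77.7% of its L.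

Both ways are read off blue and green, but they part on amber, so test the reversal on blue. Its forward constant reads 0.929 M⁻¹ h⁻¹ from the first reading, but 1.94 M⁻¹ h⁻¹ between 4.2 h and 6.6 h, twice as much. The later figure rests on a small difference of scattered readings, but under the reversal blue's forward constant does not stay level, so drop the reversal and commit to the even level.

The forecast gives orders round the blue charge of 1.6 (1 to 2.2) in Q and 1.3 (0.9 to 1.8) in L, and 70% (65% to 73%) of amber's L, holding that amber “should be at equilibrium by 9.5 h”.

The amber flask gives 76.1% of its L at 9.5 h, and round the blue charge the orders are 1.4 in Q and 1.1 in L.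

    L + Q → J (0.4896 M⁻¹ h⁻¹)
    L + 2 Q → J + Q (1.516 M⁻² h⁻¹)
    L + Q + J → 2 J (29.16 M⁻² h⁻¹)
    2 Q → Xo (1.505 M⁻¹ h⁻¹)

The turning of Q into Xo moves the readings by 25 times the scatter, root mean square. Amber's 0.457 M of J at 9.5 h, taken as its plateau, reads as an even level of 0.166 M. On violet, the even level 0.153 M gives 0.0299 M of J as the plateau, and violet's readings climb from 0.0204 M at 6.6 h to 0.0236 M at 9.5 h.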